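Cuts (oxolane numbered O1, C2 aryl, C3 spiro, C4 arylmethyl, C5): both O–Si bonds; the oxirane C3–O bond, back to an exocyclic C3=CH2; then C2–C3 and C5–O1 together, which leaves aldehyde 2 and the three-carbon unit 13; last C4–CH2Ar, back to an acyloxazolidinone enolate and benzylic bromide 6.
Feature used: the spiro-oxirane carbon C3 is a masked 1,1-disubstituted alkene carbon lying between benzylic C2 (an aldehyde carbon once O1 is double-bonded to it) and, through C4, the primary ether carbon C5. One C3–C4–C5 unit can therefore carry an alkenyl-metal donor at C3 and a sulfonate acceptor at C5 and add across C2=O1.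
Forward: the open-chain C3–C5 piece is made first; the oxolane ring arises in one pot by Ni/Cr alkenylation of 2 and 5-exo-tet etherification; the oxirane ring follows by epoxidation; desilylation ends the route.
Stereochemistry: C4 from the (R)-4-benzyloxazolidinone auxiliary (Evans alkylation); C2 from the chiral oxazoline–sulfonamide ligand on chromium; C3 from substrate control, the peracid adding anti to the cis C2-aryl and C4-arylmethyl groups.

Key step: step 10

Assumption: the (R)-configured ligand L is taken to send the alkenyl group to the Re face of 2; if the first run shows the opposite sense, its (S)-antipode is used and nothing else changes.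
Remark: ligand L is (R)-N-[2-(4-isopropyl-4,5-dihydro-1,3-oxazol-2-yl)-6-methoxyphenyl]methanesulfonamide, a catalyst component made separately from D-valinol and not counted in the steps.

Step 1
Reactants: 1 vanillin (4-hydroxy-3-methoxybenzaldehyde)
Product: 2 3-methoxy-4-(triisopropylsilyloxy)benzaldehyde
Conditions: i-Pr3SiCl, imidazole, DMF, rt
Reagents that add atoms: triisopropylsilyl chloride, CC(C)[Si](Cl)(C(C)C)C(C)C
Why: Routine phenol silylation; the hindered aryl triisopropylsilyl ether should survive the later basic, reducing and organochromium steps until fluoride is applied.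

Step 2
Reactants: 3 isovanillin (3-hydroxy-4-methoxybenzaldehyde)
Product: 4 4-methoxy-3-(triisopropylsilyloxy)benzaldehyde
Conditions: i-Pr3SiCl, imidazole, DMF, rt
Reagents that add atoms: triisopropylsilyl chloride, CC(C)[Si](Cl)(C(C)C)C(C)C
Why: Same phenol silylation as in step 1, placing the protecting group before the benzylic position is activated.

Step 3
Reactants: 4 4-methoxy-3-(triisopropylsilyloxy)benzaldehyde
Product: 5 [4-methoxy-3-(triisopropylsilyloxy)phenyl]methanol
Conditions: NaBH4, MeOH, 0 °C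
Reagents that add atoms: none
Why: Borohydride reduction of an aryl aldehyde to the benzylic alcohol, which leaves the aryl silyl ether intact.

Step 4
Reactants: 5 [4-methoxy-3-(triisopropylsilyloxy)phenyl]methanol
Product: 6 4-(bromomethyl)-1-methoxy-2-(triisopropylsilyloxy)benzene
Conditions: CBr4, PPh3, CH2Cl2, 0 °C
Reagents that add atoms: carbon tetrabromide, BrC(Br)(Br)Br
Why: Appel bromination under neutral conditions should give the reactive 4-methoxybenzyl-type bromide, to be used without storage.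

Step 5
Reactants: 7 but-3-ynoic acid
Product: 8 3-iodobut-3-enoic acid
Conditions: aq. HI (57%), 0 °C → rt
Reagents that add atoms: hydrogen iodide, I
Why: Markovnikov hydroiodination of the terminal alkyne places iodine on the internal carbon and should give the 2-iodoalk-1-ene unit with the double bond kept out of conjugation with the acid.

Step 6
Reactants: 8 3-iodobut-3-enoic acid; 9 (R)-4-benzyloxazolidin-2-one
Product: 10 (R)-4-benzyl-3-(3-iodobut-3-enoyl)oxazolidin-2-one
Conditions: t-BuCOCl, Et3N, THF, −78 → 0 °C; then 9 pre-lithiated with n-BuLi, THF, −78 °C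
Reagents that add atoms: none
Why: N-Acylation of the lithiated oxazolidinone by the mixed pivalic anhydride; the low temperature should keep the β,γ-double bond from moving into conjugation.

Step 7
Reactants: 10 (R)-4-benzyl-3-(3-iodobut-3-enoyl)oxazolidin-2-one; 6 4-(bromomethyl)-1-methoxy-2-(triisopropylsilyloxy)benzene
Product: 11 (4R)-4-benzyl-3-[(2S)-3-iodo-2-{[4-methoxy-3-(triisopropylsilyloxy)phenyl]methyl}but-3-enoyl]oxazolidin-2-one
Conditions: NaN(SiMe3)2, THF, −78 °C; then 6, −78 °C
Reagents that add atoms: none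
Why: Evans asymmetric alkylation, in which the chelated Z sodium enolate is attacked at its α-carbon on the face opposite the auxiliary benzyl group, so that the (R)-auxiliary sets the (2S) centre (the later C4), while the fast reaction of the activated bromide at −78 °C is relied on to outrun loss of iodide from the dienolate.

Step 8
Reactants: 11 (4R)-4-benzyl-3-[(2S)-3-iodo-2-{[4-methoxy-3-(triisopropylsilyloxy)phenyl]methyl}but-3-enoyl]oxazolidin-2-one
Product: 12 (2S)-3-iodo-2-{[4-methoxy-3-(triisopropylsilyloxy)phenyl]methyl}but-3-en-1-ol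
Conditions: LiBH4, H2O (1 equiv), Et2O, 0 °C
Reagents that add atoms: none
Why: Reductive cleavage of the imide at the exocyclic carbonyl should release the primary alcohol and the auxiliary without touching the alkenyl iodide, the silyl ether or the stereocentre.

Step 9
Reactants: 12 (2S)-3-iodo-2-{[4-methoxy-3-(triisopropylsilyloxy)phenyl]methyl}but-3-en-1-ol
Product: 13 (2S)-3-iodo-2-{[4-methoxy-3-(triisopropylsilyloxy)phenyl]methyl}but-3-en-1-yl 4-methylbenzenesulfonate
Conditions: TsCl, Et3N, DMAP (cat.), CH2Cl2, 0 °C → rt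
Reagents that add atoms: 4-methylbenzenesulfonyl chloride, Cc1ccc(cc1)S(Cl)(=O)=O
Why: Sulfonylation of the primary alcohol installs the leaving group on the future C5 without affecting the stereocentre.

Step 10
Reactants: 13 (2S)-3-iodo-2-{[4-methoxy-3-(triisopropylsilyloxy)phenyl]methyl}but-3-en-1-yl 4-methylbenzenesulfonate; 2 3-methoxy-4-(triisopropylsilyloxy)benzaldehyde
Product: 16 (2R,4R)-2-[3-methoxy-4-(triisopropylsilyloxy)phenyl]-4-{[4-methoxy-3-(triisopropylsilyloxy)phenyl]methyl}-3-methylideneoxolane, via trimethylsilyl ether 14 (not isolated), via allylic alcohol 15 (not isolated)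
Conditions: CrCl2 (10 mol%), ligand L (11 mol%), Et3N (11 mol%), NiCl2(2,9-dimethyl-1,10-phenanthroline) (2 mol%), Mn powder, Me3SiCl, MeCN, rt; then MeOH, K2CO3, rt, same flask
Reagents that add atoms: none
Why: Zerovalent nickel inserts into the C–I bond of 13 and passes the alkenyl group to chromium, the trivalent alkenylchromium adds to the carbonyl carbon of 2 (bond C2–C3), Me3SiCl takes the alkoxide off chromium as 14 so that Mn can return divalent chromium, and methanolic K2CO3 then unmasks 15, whose alkoxide displaces the primary tosylate (bond C5–O1). The closest known reaction type is the catalytic asymmetric Nozaki–Hiyama–Kishi coupling of 2-iodoalk-1-enes that carry a leaving group on the fourth carbon, followed by SN2 closure to 3-methylene-oxolanes. The oxolane closes 5-exo-tet by Williamson etherification at the non-stereogenic C5. The new stereocentre C2 is set under reagent control by the oxazoline–sulfonamide ligand on chromium, which should deliver the alkenyl group to the Re face of the aldehyde to give the (R)-carbinol and hence the 2,4-cis oxolane, while C4 is carried over from 13 because neither bond is made at it. The step needs chemoselectivity (the alkenyl metal must add to the aldehyde and neither attack the tosylate nor close a three-membered ring onto C5), which the low basicity and low SN2 reactivity of organochromium secure, and facial selectivity at C2, which the weak 1,3-bias of C4 cannot give and the ligand must.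

Step 11
Reactants: 16 (2R,4R)-2-[3-methoxy-4-(triisopropylsilyloxy)phenyl]-4-{[4-methoxy-3-(triisopropylsilyloxy)phenyl]methyl}-3-methylideneoxolane
Product: 17 (3S,4S,7S)-4-[3-methoxy-4-(triisopropylsilyloxy)phenyl]-7-{[4-methoxy-3-(triisopropylsilyloxy)phenyl]methyl}-1,5-dioxaspiro[2.4]heptane
Conditions: mCPBA, NaHCO3, CH2Cl2, 0 °C
Reagents that add atoms: 3-chloroperoxybenzoic acid, OOC(=O)c1cccc(Cl)c1
Why: Prilezhaev epoxidation of the exocyclic alkene, in which the peracid should approach the face anti to the cis aryl and arylmethyl groups on the two flanking ring carbons and so place the oxirane oxygen trans to both (3S), the bicarbonate buffer protecting the acid-labile spiro-oxirane.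

Step 12
Reactants: 17 (3S,4S,7S)-4-[3-methoxy-4-(triisopropylsilyloxy)phenyl]-7-{[4-methoxy-3-(triisopropylsilyloxy)phenyl]methyl}-1,5-dioxaspiro[2.4]heptane
Product: 18 (3S,4S,7S)-4-(4-hydroxy-3-methoxyphenyl)-7-[(3-hydroxy-4-methoxyphenyl)methyl]-1,5-dioxaspiro[2.4]heptane (CNP0184956.1)
Conditions: Bu4NF, AcOH (1:1), THF, 0 °C
Reagents that add atoms: none
Why: Fluoride cleavage of both aryl silyl ethers, with acetic acid protonating each phenoxide at once so that neither oxirane opening nor ring-opening at C2 through a quinone methide should compete.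

Compound list
1 | vanillin (4-hydroxy-3-methoxybenzaldehyde) | COc1cc(C=O)ccc1O | starting material
2 | 3-methoxy-4-(triisopropylsilyloxy)benzaldehyde | COc1cc(C=O)ccc1O[Si](C(C)C)(C(C)C)C(C)C | intermediate
3 | isovanillin (3-hydroxy-4-methoxybenzaldehyde) | COc1ccc(C=O)cc1O | starting material
4 | 4-methoxy-3-(triisopropylsilyloxy)benzaldehyde | COc1ccc(C=O)cc1O[Si](C(C)C)(C(C)C)C(C)C | intermediate
5 | [4-methoxy-3-(triisopropylsilyloxy)phenyl]methanol | COc1ccc(CO)cc1O[Si](C(C)C)(C(C)C)C(C)C | intermediate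
6 | 4-(bromomethyl)-1-methoxy-2-(triisopropylsilyloxy)benzene | COc1ccc(CBr)cc1O[Si](C(C)C)(C(C)C)C(C)C | intermediate
7 | but-3-ynoic acid | C#CCC(=O)O | starting material
8 | 3-iodobut-3-enoic acid | C=C(I)CC(=O)O | intermediate
9 | (R)-4-benzyloxazolidin-2-one | O=C1N[C@H](Cc2ccccc2)CO1 | starting material
10 | (R)-4-benzyl-3-(3-iodobut-3-enoyl)oxazolidin-2-one | C=C(I)CC(=O)N1[C@H](Cc2ccccc2)COC1=O | intermediate
11 | (4R)-4-benzyl-3-[(2S)-3-iodo-2-{[4-methoxy-3-(triisopropylsilyloxy)phenyl]methyl}but-3-enoyl]oxazolidin-2-one | COc1ccc(C[C@H](C(I)=C)C(=O)N2[C@H](Cc3ccccc3)COC2=O)cc1O[Si](C(C)C)(C(C)C)C(C)C | intermediate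
12 | (2S)-3-iodo-2-{[4-methoxy-3-(triisopropylsilyloxy)phenyl]methyl}but-3-en-1-ol | COc1ccc(C[C@H](C(I)=C)CO)cc1O[Si](C(C)C)(C(C)C)C(C)C | intermediate
13 | (2S)-3-iodo-2-{[4-methoxy-3-(triisopropylsilyloxy)phenyl]methyl}but-3-en-1-yl 4-methylbenzenesulfonate | COc1ccc(C[C@H](C(I)=C)COS(=O)(=O)c2ccc(C)cc2)cc1O[Si](C(C)C)(C(C)C)C(C)C | intermediate
14 | (2R,4R)-4-[3-methoxy-4-(triisopropylsilyloxy)phenyl]-2-{[4-methoxy-3-(triisopropylsilyloxy)phenyl]methyl}-3-methylidene-4-(trimethylsilyloxy)butyl 4-methylbenzenesulfonate | COc1ccc(C[C@@H](COS(=O)(=O)c2ccc(C)cc2)C(=C)[C@@H](O[Si](C)(C)C)c2ccc(O[Si](C(C)C)(C(C)C)C(C)C)c(OC)c2)cc1O[Si](C(C)C)(C(C)C)C(C)C | intermediate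
15 | (2R,4R)-4-hydroxy-4-[3-methoxy-4-(triisopropylsilyloxy)phenyl]-2-{[4-methoxy-3-(triisopropylsilyloxy)phenyl]methyl}-3-methylidenebutyl 4-methylbenzenesulfonate | COc1ccc(C[C@@H](COS(=O)(=O)c2ccc(C)cc2)C(=C)[C@@H](O)c2ccc(O[Si](C(C)C)(C(C)C)C(C)C)c(OC)c2)cc1O[Si](C(C)C)(C(C)C)C(C)C | intermediate
16 | (2R,4R)-2-[3-methoxy-4-(triisopropylsilyloxy)phenyl]-4-{[4-methoxy-3-(triisopropylsilyloxy)phenyl]methyl}-3-methylideneoxolane | COc1ccc(C[C@H]2CO[C@@H](c3ccc(O[Si](C(C)C)(C(C)C)C(C)C)c(OC)c3)C2=C)cc1O[Si](C(C)C)(C(C)C)C(C)C | intermediate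
17 | (3S,4S,7S)-4-[3-methoxy-4-(triisopropylsilyloxy)phenyl]-7-{[4-methoxy-3-(triisopropylsilyloxy)phenyl]methyl}-1,5-dioxaspiro[2.4]heptane | COc1ccc(C[C@H]2CO[C@@H](c3ccc(O[Si](C(C)C)(C(C)C)C(C)C)c(OC)c3)[C@@]23CO3)cc1O[Si](C(C)C)(C(C)C)C(C)C | intermediate
18 | (3S,4S,7S)-4-(4-hydroxy-3-methoxyphenyl)-7-[(3-hydroxy-4-methoxyphenyl)methyl]-1,5-dioxaspiro[2.4]heptane | COc1ccc(C[C@H]2CO[C@@H](c3ccc(O)c(OC)c3)[C@@]23CO3)cc1O | target

Total steps: 12. Longest linear sequence: 9 steps (3 → 4 → 5 → 6 → 11 → 12 → 13 → 16 → 17 → 18, steps 2, 3, 4, 7, 8, 9, 10, 11, 12).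

Steps most likely to fail

Step 10. The ligand may give poor facial selectivity at C2 against the adjacent C4 centre, pinacol coupling of the aromatic aldehyde may compete, or the aryl silyl ethers may erode in the methanolic stage. The fallback sets out from 13 and 2 and separates the two events. A ligand-free stoichiometric coupling (CrCl2, catalytic NiCl2, DMF, rt, aqueous work-up) should give 15 together with its C4 epimer, (2R,4S)-4-hydroxy-4-[3-methoxy-4-(triisopropylsilyloxy)phenyl]-2-{[4-methoxy-3-(triisopropylsilyloxy)phenyl]methyl}-3-methylidenebutyl 4-methylbenzenesulfonate F1, and the two are separated by chromatography. Isolated 15 is closed to 16 with KN(SiMe3)2 in THF at −78 → 0 °C. F1 is inverted by a Mitsunobu reaction (4-nitrobenzoic acid, PPh3, DIAD) to (2R,4R)-4-[3-methoxy-4-(triisopropylsilyloxy)phenyl]-2-{[4-methoxy-3-(triisopropylsilyloxy)phenyl]methyl}-3-methylidene-4-(4-nitrobenzoyloxy)butyl 4-methylbenzenesulfonate F2. K2CO3 in MeOH then removes the ester and closes the ring, so both streams come back to the route at 16.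

Step 7. The dienolate may lose iodide to give an allenoyl imide, or the double bond may drift into conjugation, before alkylation is complete. The fallback sets out from 9 and 6 and puts the alkenyl leaving group in after the stereocentre is made.
- Lithiated 9 is acylated with but-3-enoyl chloride to (R)-4-benzyl-3-(but-3-enoyl)oxazolidin-2-one F3.
- Evans alkylation (NaN(SiMe3)2, then 6, −78 °C) gives (4R)-4-benzyl-3-[(2R)-2-{[4-methoxy-3-(triisopropylsilyloxy)phenyl]methyl}but-3-enoyl]oxazolidin-2-one F4.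
- LiBH4 gives (2R)-2-{[4-methoxy-3-(triisopropylsilyloxy)phenyl]methyl}but-3-en-1-ol F5, and TsCl/Et3N gives (2R)-2-{[4-methoxy-3-(triisopropylsilyloxy)phenyl]methyl}but-3-en-1-yl 4-methylbenzenesulfonate F6.
- Wacker–Tsuji oxidation (PdCl2, CuCl, O2, DMF/H2O) gives (2S)-2-{[4-methoxy-3-(triisopropylsilyloxy)phenyl]methyl}-3-oxobutyl 4-methylbenzenesulfonate F7.
- Kinetic enolisation at the methyl group (KN(SiMe3)2, PhNTf2, THF, −78 °C) gives (2S)-2-{[4-methoxy-3-(triisopropylsilyloxy)phenyl]methyl}-3-(trifluoromethylsulfonyloxy)but-3-en-1-yl 4-methylbenzenesulfonate F8.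
- F8 takes the place of 13 under the conditions of step 10 (alkenyl triflates are standard partners in Ni/Cr couplings) and the route is rejoined at 16.

Step 12. Once phenoxides form, the spiro-oxirane may open or the oxolane may open at C2 through a quinone methide. The fallback sets out from 16 and reverses the order of the last two operations, so that no deprotection follows epoxide formation. Bu4NF in THF gives 4-[(2R,4R)-4-[(3-hydroxy-4-methoxyphenyl)methyl]-3-methylideneoxolan-2-yl]-2-methoxyphenol F9. Buffered mCPBA (NaHCO3, CH2Cl2, 0 °C) then epoxidises the free bisphenol from the same open face, as is done with simple allyl-guaiacols, and the route is rejoined at 18.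

Further compounds
F1 | step 10 | (2R,4S)-4-hydroxy-4-[3-methoxy-4-(triisopropylsilyloxy)phenyl]-2-{[4-methoxy-3-(triisopropylsilyloxy)phenyl]methyl}-3-methylidenebutyl 4-methylbenzenesulfonate | COc1ccc(C[C@@H](COS(=O)(=O)c2ccc(C)cc2)C(=C)[C@H](O)c2ccc(O[Si](C(C)C)(C(C)C)C(C)C)c(OC)c2)cc1O[Si](C(C)C)(C(C)C)C(C)C
F2 | step 10 | (2R,4R)-4-[3-methoxy-4-(triisopropylsilyloxy)phenyl]-2-{[4-methoxy-3-(triisopropylsilyloxy)phenyl]methyl}-3-methylidene-4-(4-nitrobenzoyloxy)butyl 4-methylbenzenesulfonate | COc1ccc(C[C@@H](COS(=O)(=O)c2ccc(C)cc2)C(=C)[C@@H](OC(=O)c2ccc(cc2)[N+](=O)[O-])c2ccc(O[Si](C(C)C)(C(C)C)C(C)C)c(OC)c2)cc1O[Si](C(C)C)(C(C)C)C(C)C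
F3 | step 7 | (R)-4-benzyl-3-(but-3-enoyl)oxazolidin-2-one | C=CCC(=O)N1[C@H](Cc2ccccc2)COC1=O
F4 | step 7 | (4R)-4-benzyl-3-[(2R)-2-{[4-methoxy-3-(triisopropylsilyloxy)phenyl]methyl}but-3-enoyl]oxazolidin-2-one | COc1ccc(C[C@H](C=C)C(=O)N2[C@H](Cc3ccccc3)COC2=O)cc1O[Si](C(C)C)(C(C)C)C(C)C
F5 | step 7 | (2R)-2-{[4-methoxy-3-(triisopropylsilyloxy)phenyl]methyl}but-3-en-1-ol | COc1ccc(C[C@H](C=C)CO)cc1O[Si](C(C)C)(C(C)C)C(C)C
F6 | step 7 | (2R)-2-{[4-methoxy-3-(triisopropylsilyloxy)phenyl]methyl}but-3-en-1-yl 4-methylbenzenesulfonate | COc1ccc(C[C@H](C=C)COS(=O)(=O)c2ccc(C)cc2)cc1O[Si](C(C)C)(C(C)C)C(C)C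
F7 | step 7 | (2S)-2-{[4-methoxy-3-(triisopropylsilyloxy)phenyl]methyl}-3-oxobutyl 4-methylbenzenesulfonate | COc1ccc(C[C@H](C(C)=O)COS(=O)(=O)c2ccc(C)cc2)cc1O[Si](C(C)C)(C(C)C)C(C)C
F8 | step 7 | (2S)-2-{[4-methoxy-3-(triisopropylsilyloxy)phenyl]methyl}-3-(trifluoromethylsulfonyloxy)but-3-en-1-yl 4-methylbenzenesulfonate | COc1ccc(C[C@H](C(=C)OS(=O)(=O)C(F)(F)F)COS(=O)(=O)c2ccc(C)cc2)cc1O[Si](C(C)C)(C(C)C)C(C)C
F9 | step 12 | 4-[(2R,4R)-4-[(3-hydroxy-4-methoxyphenyl)methyl]-3-methylideneoxolan-2-yl]-2-methoxyphenol | COc1ccc(C[C@H]2CO[C@@H](c3ccc(O)c(OC)c3)C2=C)cc1O
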